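**Retrosynthetic overview** (rings lettered A to H from the 2,4,6-trihydroxyphenyl end to the 3,4,5-trihydroxyphenyl end)
1. Target 17 comes from its henicosa-O-methyl ether 16 by global O-demethylation; all 21 hydroxyls are carried as OMe.
2. 16 is cut at the four unhindered aryl C–O bonds A–B, C–D, E–F and G–H. The first three are made by C–H borylation at the only unflanked C–H followed by oxidative C–O coupling, and G–H by Ullmann coupling.
3. The three hindered ether bonds B–C, D–E and F–G, plus the neighbouring C–O of rings C, E and G, all sit in one two-ring phenol 8. It is made once, in one step, by an aryne aryloxy-hydroxylation.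
4. No ring is built: all eight benzene rings come from three catalogue arenes (1, 2, 14). Joining order: F–G, then H, then D–E, then B–C, then A.
5. No stereochemical operation is required.

Assumption: the target SMILES has no stereocentre, no double-bond geometry and no stable axis (the diaryl ethers rotate freely), so it is achiral and nothing has to be set; 1, 2 and 14 are taken as commercial.

**Step 1**
Reactants: 1 2,6-dimethoxyphenol (syringol); 2 5-bromo-1,2,3-trimethoxybenzene
Product: 8 6-(2,6-dimethoxyphenoxy)-2,3,4-trimethoxyphenol, via lithium 2,6-dimethoxyphenoxide 3 (not isolated), via bromoaryllithium 4 (not isolated), via 3,4,5-trimethoxybenzyne 5 (not isolated), via aryloxyaryllithium 6 (not isolated), via lithium aryltrimethoxyborate 7 (not isolated)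
Conditions: 1 (2.5 equiv), lithium 2,2,6,6-tetramethylpiperidide (3.8 equiv, from 2,2,6,6-tetramethylpiperidine + n-butyllithium), THF, −78 °C; 2 (1.0 equiv) added slowly, −30 → 0 °C; B(OMe)3, −78 °C → rt; AcOH, 30% H2O2, 0 °C → rt
Reagents that add atoms: hydrogen peroxide, OO
Why: Proposed new method: an aryne 1,2-aryloxy-hydroxylation (three-component phenoxide/aryne/borate coupling) in which the amide base lithiates 2 at its only C–H (between Br and OMe) and loss of LiBr gives aryne 5; the phenoxide oxygen of 3 (both ortho carbons blocked) adds at the aryne carbon remote from the adjacent OMe (inductive/distortion control, as in cine-substitution of 3-haloanisoles), placing the carbanion between OAr and OMe, where it is chelate-stabilised and is the same species that ortho-lithiation would give, so proton shuttling through the free amine is self-correcting; borylation and peroxide oxidation turn C–Li into C–OH; the closest known reactions are base-mediated aryne O-arylation of phenols and amino- or thio-metalation of arynes with electrophile trapping; no stereocentre is formed.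

**Step 2**
Reactants: 8 6-(2,6-dimethoxyphenoxy)-2,3,4-trimethoxyphenol; 2 5-bromo-1,2,3-trimethoxybenzene
Product: 9 1-(2,6-dimethoxyphenoxy)-3,4,5-trimethoxy-2-(3,4,5-trimethoxyphenoxy)benzene (permethylated rings F–G–H)
Conditions: 2 (1.5 equiv), CuI (10 mol%), picolinic acid (20 mol%), K3PO4 (2 equiv), DMSO, 100 °C, N2
Reagents that add atoms: none
Why: Ligand-accelerated Ullmann diaryl ether synthesis joins a di-ortho-substituted phenol to an aryl bromide whose two ortho positions are free, the pairing this catalyst system handles well; no stereocentre is formed.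

**Step 3**
Reactants: 9 permethylated trimer F–G–H; 8 6-(2,6-dimethoxyphenoxy)-2,3,4-trimethoxyphenol
Product: 11 permethylated pentamer D–E–F–G–H (tridecamethyl ether; ring D para C–H free), via trimer pinacol boronate 10 (not isolated)
Conditions: [Ir(OMe)(cod)]2 (1.5 mol%), 4,4'-di-tert-butyl-2,2'-bipyridine (3 mol%), B2pin2 (1.0 equiv), THF, 80 °C; volatiles evaporated; then 8 (2 equiv), Cu(OAc)2 (30 mol%), pyridine, 4 Å MS, MeCN, O2 (1 atm), 50 °C
Reagents that add atoms: none
Why: Iridium-catalysed C–H borylation (Hartwig–Miyaura type) is sterically controlled and the para C–H of ring F is the only C–H in 9 with no ortho substituent, and the electron-rich boronate then undergoes Chan–Lam oxidative C–O coupling with hindered phenol 8 under conditions (O2, MeCN, pyridine) that should deactivate the iridium catalyst so 8 is not borylated; no stereocentre is formed.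

**Step 4**
Reactants: 11 permethylated pentamer D–E–F–G–H; 8 6-(2,6-dimethoxyphenoxy)-2,3,4-trimethoxyphenol
Product: 13 permethylated heptamer B–C–D–E–F–G–H (octadecamethyl ether; ring B para C–H free), via pentamer pinacol boronate 12 (not isolated)
Conditions: [Ir(OMe)(cod)]2 (2 mol%), 4,4'-di-tert-butyl-2,2'-bipyridine (4 mol%), B2pin2 (1.0 equiv), THF, 80 °C; volatiles evaporated; then 8 (2 equiv), Cu(OAc)2 (30 mol%), pyridine, 4 Å MS, MeCN, O2 (1 atm), 50 °C
Reagents that add atoms: none
Why: Same C–H borylation/Chan–Lam sequence: ring F is now flanked on every C–H, so the para C–H of ring D is the single unhindered site; no stereocentre is formed.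

**Step 5**
Reactants: 13 permethylated heptamer B–C–D–E–F–G–H; 14 2,4,6-trimethoxyphenol
Product: 16 henicosa-O-methyl ether of the target (rings A–H), via heptamer pinacol boronate 15 (not isolated)
Conditions: [Ir(OMe)(cod)]2 (2.5 mol%), 4,4'-di-tert-butyl-2,2'-bipyridine (5 mol%), B2pin2 (1.0 equiv), THF, 80 °C; volatiles evaporated; then 14 (3 equiv), Cu(OAc)2 (30 mol%), pyridine, 4 Å MS, MeCN, O2 (1 atm), 40 °C
Reagents that add atoms: none
Why: The same sterically controlled C–H borylation marks the para C–H of ring B, and Chan–Lam C–O coupling with the electron-rich phenol 14 installs ring A through its hindered oxygen; no stereocentre is formed.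

**Step 6**
Reactants: 16 henicosa-O-methyl ether of the target
Product: 17 target CNP0206369.0
Conditions: BBr3 (45 equiv), CH2Cl2, −78 °C → rt, 36 h, Ar; H2O, 0 °C; Sephadex LH-20 then C18, degassed solvents
Reagents that add atoms: none
Why: Lewis-acid cleavage of aryl methyl ethers with BBr3 (O–B complexation, bromide attack at methyl) removes all 21 methyl groups while diaryl ether C–O bonds, which have no alkyl carbon to attack, remain; no stereocentre is present.

**Compound list**
1 | 2,6-dimethoxyphenol (syringol) | COc1cccc(OC)c1O | starting material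
2 | 5-bromo-1,2,3-trimethoxybenzene | COc1cc(Br)cc(OC)c1OC | starting material
3 | lithium 2,6-dimethoxyphenoxide | [Li+].[O-]c1c(OC)cccc1OC | intermediate (not isolated)
4 | (6-bromo-2,3,4-trimethoxyphenyl)lithium | [Li]c1c(Br)cc(OC)c(OC)c1OC | intermediate (not isolated)
5 | 3,4,5-trimethoxybenzyne (1,2-didehydro-3,4,5-trimethoxybenzene) | COC1=CC#CC(OC)=C1OC | intermediate (not isolated)
6 | [6-(2,6-dimethoxyphenoxy)-2,3,4-trimethoxyphenyl]lithium | [Li]c1c(OC)c(OC)c(OC)cc1Oc1c(OC)cccc1OC | intermediate (not isolated)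
7 | lithium [6-(2,6-dimethoxyphenoxy)-2,3,4-trimethoxyphenyl]trimethoxyborate | [Li+].CO[B-](OC)(OC)c1c(OC)c(OC)c(OC)cc1Oc1c(OC)cccc1OC | intermediate (not isolated)
8 | 6-(2,6-dimethoxyphenoxy)-2,3,4-trimethoxyphenol (two-ring unit used for F–G, D–E and B–C) | COc1cccc(OC)c1Oc1cc(OC)c(OC)c(OC)c1O | intermediate
9 | 1-(2,6-dimethoxyphenoxy)-3,4,5-trimethoxy-2-(3,4,5-trimethoxyphenoxy)benzene (permethylated trimer F–G–H) | COc1cccc(OC)c1Oc1cc(OC)c(OC)c(OC)c1Oc1cc(OC)c(OC)c(OC)c1 | intermediate
10 | 9 carrying a 4,4,5,5-tetramethyl-1,3,2-dioxaborolan-2-yl group at the para carbon of ring F | COc1cc(B2OC(C)(C)C(C)(C)O2)cc(OC)c1Oc1cc(OC)c(OC)c(OC)c1Oc1cc(OC)c(OC)c(OC)c1 | intermediate (not isolated)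
11 | permethylated pentamer D–E–F–G–H: 9 whose ring F para carbon carries the oxygen of a 6-(2,6-dimethoxyphenoxy)-2,3,4-trimethoxyphenoxy group (rings E and D) | COc1cccc(OC)c1Oc1cc(OC)c(OC)c(OC)c1Oc1cc(OC)c(Oc2cc(OC)c(OC)c(OC)c2Oc2cc(OC)c(OC)c(OC)c2)c(OC)c1 | intermediate
12 | 11 carrying the pinacol boronate at the para carbon of ring D | COc1cc(B2OC(C)(C)C(C)(C)O2)cc(OC)c1Oc1cc(OC)c(OC)c(OC)c1Oc1cc(OC)c(Oc2cc(OC)c(OC)c(OC)c2Oc2cc(OC)c(OC)c(OC)c2)c(OC)c1 | intermediate (not isolated)
13 | permethylated heptamer B–C–D–E–F–G–H: 11 whose ring D para carbon carries a further 6-(2,6-dimethoxyphenoxy)-2,3,4-trimethoxyphenoxy group (rings C and B) | COc1cccc(OC)c1Oc1cc(OC)c(OC)c(OC)c1Oc1cc(OC)c(Oc2cc(OC)c(OC)c(OC)c2Oc2cc(OC)c(Oc3cc(OC)c(OC)c(OC)c3Oc3cc(OC)c(OC)c(OC)c3)c(OC)c2)c(OC)c1 | intermediate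
14 | 2,4,6-trimethoxyphenol | COc1cc(OC)c(O)c(OC)c1 | starting material
15 | 13 carrying the pinacol boronate at the para carbon of ring B | COc1cc(B2OC(C)(C)C(C)(C)O2)cc(OC)c1Oc1cc(OC)c(OC)c(OC)c1Oc1cc(OC)c(Oc2cc(OC)c(OC)c(OC)c2Oc2cc(OC)c(Oc3cc(OC)c(OC)c(OC)c3Oc3cc(OC)c(OC)c(OC)c3)c(OC)c2)c(OC)c1 | intermediate (not isolated)
16 | henicosa-O-methyl ether of the target: 13 whose ring B para carbon carries a 2,4,6-trimethoxyphenoxy group (ring A) | COc1cc(OC)c(Oc2cc(OC)c(Oc3cc(OC)c(OC)c(OC)c3Oc3cc(OC)c(Oc4cc(OC)c(OC)c(OC)c4Oc4cc(OC)c(Oc5cc(OC)c(OC)c(OC)c5Oc5cc(OC)c(OC)c(OC)c5)c(OC)c4)c(OC)c3)c(OC)c2)c(OC)c1 | intermediate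
17 | CNP0206369.0 (all 21 OMe of 16 replaced by OH; achiral) | Oc1cc(O)c(Oc2cc(O)c(Oc3cc(O)c(O)c(O)c3Oc3cc(O)c(Oc4cc(O)c(O)c(O)c4Oc4cc(O)c(Oc5cc(O)c(O)c(O)c5Oc5cc(O)c(O)c(O)c5)c(O)c4)c(O)c3)c(O)c2)c(O)c1 | target

**Totals**
Total steps: 6. Longest linear sequence: 6 (8 is made once and used in steps 2, 3 and 4).

**Steps most likely to fail**

Step 1 (the proposed new aryne aryloxy-hydroxylation). The aryne may be consumed by the amide base or by aryllithiums 4 or 6 faster than by phenoxide 3, or 3 may react through its para carbon. The fallback uses known chemistry, sets out from 1 and 2 and returns at 8. Ullmann coupling of 1 with 2 (CuI, picolinic acid, K3PO4, DMSO, 100 °C) gives the symmetric ether 5-(2,6-dimethoxyphenoxy)-1,2,3-trimethoxybenzene F1. Directed ortho-lithiation of F1 (n-butyllithium, THF, 0 °C) at one of its two equivalent C–H positions flanked by OAr and OMe gives the same aryllithium 6. B(OMe)3 converts 6 to 7, and H2O2/AcOH gives 8.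

Step 5 (C–H borylation/Chan–Lam on the largest substrate). Coupling of a pinacol boronate under catalytic divalent copper may be slow, and 14 is easily oxidised to a quinone under O2. The fallback sets out from 13 and returns at 16. Borylation of 13 as before gives 15, which is treated in the same flask with CuI, 1,10-phenanthroline and KI in MeOH/H2O under air at 80 °C (ipso-iododeboronation). This gives the heptamer iodide (13 with iodine at the para carbon of ring B) F2. F2 is coupled with 14 under oxygen-free Ullmann conditions (CuI, picolinic acid, K3PO4, DMSO, 90 °C, N2) to give 16.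

Step 6 (21-fold demethylation). Under-cleaved congeners and air oxidation of the free polyphenol during purification are the likely problems. The fallback sets out from 16 and returns at 17. After BBr3 cleavage the crude polyphenol is acetylated directly (Ac2O, pyridine, DMAP, rt) and purified on silica as the henicosaacetate of 17 F3; partially methylated acetates are separated and can be resubmitted. F3 is then deacetylated by acid methanolysis (HCl in degassed MeOH, 40 °C, Ar) to release 17 without basic, oxidising conditions.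

**Further compounds**
F1 | step 1 | 5-(2,6-dimethoxyphenoxy)-1,2,3-trimethoxybenzene | COc1cccc(OC)c1Oc1cc(OC)c(OC)c(OC)c1
F2 | step 5 | heptamer iodide: 13 with iodine at the para carbon of ring B | COc1cc(I)cc(OC)c1Oc1cc(OC)c(OC)c(OC)c1Oc1cc(OC)c(Oc2cc(OC)c(OC)c(OC)c2Oc2cc(OC)c(Oc3cc(OC)c(OC)c(OC)c3Oc3cc(OC)c(OC)c(OC)c3)c(OC)c2)c(OC)c1
F3 | step 6 | henicosaacetate of 17 (every OH of the target as OAc) | CC(=O)Oc1cc(OC(C)=O)c(Oc2cc(OC(C)=O)c(Oc3cc(OC(C)=O)c(OC(C)=O)c(OC(C)=O)c3Oc3cc(OC(C)=O)c(Oc4cc(OC(C)=O)c(OC(C)=O)c(OC(C)=O)c4Oc4cc(OC(C)=O)c(Oc5cc(OC(C)=O)c(OC(C)=O)c(OC(C)=O)c5Oc5cc(OC(C)=O)c(OC(C)=O)c(OC(C)=O)c5)c(OC(C)=O)c4)c(OC(C)=O)c3)c(OC(C)=O)c2)c(OC(C)=O)c1
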